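The substrate in this flask met a small excess of reagent, and I wanted to know how much of it ended as target.

substrate 0.050 M; reagent 1.20 equiv; time 1.5 h

    substrate + reagent → intermediate A (k1 = 0.48 /M/min)
    intermediate A → intermediate B (k2 = 0.059 /min)
    reagent → decomposition product (k3 = 4.3 × 10⁻⁵ /min)
    intermediate A → target (k4 = 0.15 /min)
    reagent + intermediate B ⇌ intermediate C (K5 = 6.3 /M, k5 = 0.11 /M/min)

- target at 1.5 h, in percent of the substrate charged
- amount of target if the flask were left three thousand times as long, in percent of the substrate charged

I reckoned the conversion of substrate two ways. The first held the reagent at its charge, the pseudo-first-order view. The substrate then decays with a time constant set by the first rate constant times the reagent, which gave 2.59 time constants in 1.5 h and a conversion of 92.5%.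

The second way used the fact that substrate and reagent leave one for one, so the difference between them stays constant and their ratio grows exponentially. The exponent came to 0.432, and I call that number, first rate constant times excess reagent times time, the excess count. The ratio of reagent to substrate thus rose from 1.20 to 1.85. The excess divided by that ratio less one leaves 23.6% of the substrate, a conversion of 76.4%.

The two ways parted, and the first was the one that cheated: it kept the reagent at its charge, whereas the second conversion, counted one for one, left the reagent at 36.3% of its own charge by my reckoning.

Intermediate A divides in proportion to its two constants, 0.15 /min to target and 0.059 /min to intermediate B. That share, 71.8%, was my amount for very long times, since the substrate left tends to zero as the count grows. Applied to the conversion at the asked time, it gave 54.9%, with nothing taken off for what still stood as intermediate A.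

The forecast gave 53.5% and 71.8%, saying “At 1.5 h the second-order step has consumed roughly three quarters of the substrate”. Its first figure lay a little under mine.

The flask gave 53.6% and 71.8%, with the conversion of substrate at 75.9%. A run with the reagent kept from shrinking reached 92.5%, and a run of ten times the time reached 99.7%, so the shrinking supply of reagent, together with the time given, held this flask back. The forecast's first figure stood close to the flask's, and to fall 5 points away from the flask's figure it would have to meet a flask with the reagent charge at 1.02 equiv or 1.42 equiv, the time held, or with the time at 1.14 h or 2.07 h, the amounts held. For the flask with twice the reagent, the excess count is 3.02, which gives 97.1%, and its run read 96.9%.

(Its constants come from no measurement; no experiment stands behind them.)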